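**One step fails.** In a one-step world, with the rate proportional to [first end groups] and the dosing schedule held, links in percent would not depend on the charge. Yet epsilon reaches 42 % and beta 30 %.

| setting | epsilon | beta | cedar | ash |
|---|---|---|---|---|
| first end groups | 0.14 M (fed, over 3.0 min) | 0.22 M (fed, over 3.0 min) | 0.10 M (fed, over 3.0 min) | 0.10 M |
| gas | 5.2 mM (held) | 5.2 mM (held) | 5.2 mM (held) | 5.2 mM |
| remark | run made earlier; the fed solution adds 0.25 times the starting volume | run made earlier; the fed solution adds 0.25 times the starting volume | the fed solution adds 0.25 times the starting volume | everything together at the start, the whole solution of first end groups included, so that from the start the volume is larger by 0.25 times the starting volume |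
| time |  |  | 3.0 min | 0.80 min |

| run | time / min | links / % | first end groups / % |
|---|---|---|---|
| epsilon | 0.250 | 2 | 4 |
| epsilon | 0.417 | 3 | 9 |
| epsilon | 0.833 | 9 | 18 |
| epsilon | 1.50 | 18 | 34 |
| epsilon | 3.00 | 42 | 56 |
| beta | 0.250 | 1 | 5 |
| beta | 0.833 | 5 | 22 |
| beta | 1.33 | 11 | 33 |
| beta | 2.00 | 19 | 49 |
| beta | 3.00 | 30 | 71 |

(standard deviation of a reading: 1.5 percentage points)

- charges are per starting volume, the dose included; the dosed solution carries all of it
- at the start none of second end groups is dissolved
- the analysis behind the earlier runs scatters by 1.5 percentage points, standard deviation
- steps that have been proposed: gas <-> second end groups; links -> over-reaction product; first end groups + second end groups <-> links + by-product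
- percentages count the whole charge, also what has not yet gone in

- which of the two ends with the higher amount of links, in percent of the first end groups charged ("neither" if they lie within 2 percentage points) (cedar / ash / neither)
- links at the end, in percent of the first end groups charged, cedar
- links at the end, in percent of the first end groups charged, ash

**The ceiling.** So I reckon in absolute amounts. Between 2.00 min and 3.00 min, the beta readings give links at 0.0200 M/min. This is my supply rate: links formed per minute per litre of solution present, with first end groups ample. Late epsilon reads 0.0189 M/min, though it ends with half of beta's free first end groups. I therefore take the passage of gas into second end groups as the rate-limiting step.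

**Upper bounds.** Averaged over the dose, cedar's volume times its time is 3.38 min per starting volume, so my estimated ceiling for cedar is 67.6 %. Ash, at full volume from the start, gets an estimated ceiling of 20.0 %.

**Lower bound.** Ash starts with [first end groups] at 0.0800 M, richer than the 0.0236 M I read for epsilon at 0.833 min. Epsilon's mean rate up to then, 0.0146 M/min, gives ash a floor of 14.6 %.

**Going round.** Cedar at its ceiling would hold 0.0259 M free, near that same epsilon level. I expect its rate to climb as epsilon's did, so I use 0.0146 M/min, which gives 49.3 %. That leaves 0.0405 M free, near epsilon's 0.0423 M at 1.50 min. Epsilon's mean rate up to that time, 0.0158 M/min, gives 53.4 %. I commit to cedar between these two, ahead of ash.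

**The forecast.** It says cedar, with 48 % and 18 %, formation being “limited by gas converting to second end groups”. Its ash lies inside my bracket; its cedar lies just below my 49.3 %, and each earlier reading scatters by 1.5 percentage points.

**The result.** Cedar ends at 51.8 % and ash at 19.6 %, so cedar leads.

    gas ⇌ second end groups, rate k1*(csat - [second end groups]) (kL = 4.20 /min)
    links → over-reaction product (k = 1.80 × 10⁻⁴ /min)
    first end groups + second end groups ⇌ links + by-product (K = 56.0, k = 730 /M/min)

**Ceiling again.** At its end, ash holds [second end groups] of 4.84 × 10⁻⁴ M, against a saturation concentration of 5.2 mM for gas. On the cedar recipe with 0.17 M of first end groups, my supply rate gives an estimated ceiling on links of 39.8 %, and that flask holds 35.5 %.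

The data were generated by integration from invented constants; the scatter is artificial.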